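**Retrosynthetic overview**

1. The last bond is C7–C8. C8 is the 1,1-disubstituted alkene carbon that carries the exocyclic C13 methylene and joins cyclobutane C9 to the C7 methylene inside the nine-membered ring C1–C9. A C5 vinyl group is hydroborated and coupled intramolecularly (B-alkyl Suzuki) with a C9 1-iodovinyl group.
2. Dihydropyran (O–C4–C5–C1'–ring A): the O–C(enol) bond comes from vinylogous esterification of the C4 tertiary alcohol. The C5–C1' bond comes from an enamine Michael addition of a C6 aldehyde to the syncarpic acid/isovaleraldehyde alkylidene, which sets C5 and C1'. The C6 aldehyde then becomes the vinyl group.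
3. Cyclobutane (C1, C9, C10, C11): an enantioselective allenoate–alkene [2+2] on the Me2C=CH end of an (R)-linalool-derived diol sets C1, with C4 taken from the chiral pool. Curtius degradation, alkyne homologation and α-hydroiodination give the trans C9 1-iodovinyl group.
4. Ring order: cyclobutane (step 4), dihydropyran (step 13), nine-membered carbocycle (step 14). Ring A arrives intact as syncarpic acid.

Key step: step 14

**Remarks (assumptions)**

- Atom labels: caryophyllane numbering C1–C13 for the terpene part, C1' for the isobutyl-bearing carbon, ring A for the tetramethylcyclohexenedione. TBS = tert-butyldimethylsilyl.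
- Commercial (R)-(−)-linalool of high enantiomeric purity is assumed.
- The oxazaborolidinium antipode in step 4 is taken to be the one that gives (R) at C1 of the final skeleton; both antipodes are accessible.
- Compound 21 is drawn as the open enol-aldehyde, although it should sit largely as its cyclic hemiacetal.

**Route**

Step 1
Reactants: 1 (R)-(−)-linalool
Product: 2 (3R)-3,7-dimethyloct-6-ene-1,3-diol
Conditions: 9-BBN (2.2 equiv), THF, 0 °C → rt; then 3 M NaOH, 30% H2O2, 0 °C → rt
Reagents that add atoms: hydrogen peroxide, OO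
Why: Hydroboration–oxidation, in which 9-BBN should add anti-Markovnikov to the monosubstituted vinyl group far faster than to the trisubstituted alkene, leaving the C4 carbinol centre of the chiral pool untouched.

Step 2
Reactants: 2 (3R)-3,7-dimethyloct-6-ene-1,3-diol
Product: 3 (3R)-1,3-bis[(TBS)oxy]-3,7-dimethyloct-6-ene
Conditions: TBSOTf (2.5 equiv), 2,6-lutidine, CH2Cl2, −78 → 0 °C
Reagents that add atoms: tert-butyldimethylsilyl triflate, CC(C)(C)[Si](C)(C)OS(=O)(=O)C(F)(F)F
Why: Silyl triflate silylation, reactive enough for the tertiary alcohol, removes both Lewis-basic OH groups and leaves a single alkene for the Lewis acid step.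

Step 3
Reactants: 4 but-3-ynoic acid; 5 2,2,2-trifluoroethanol
Product: 7 2,2,2-trifluoroethyl buta-2,3-dienoate, via trifluoroethyl but-3-ynoate 6 (not isolated)
Conditions: DCC, DMAP (cat.), CH2Cl2, 0 °C → rt
Reagents that add atoms: none
Why: Steglich esterification, after which DMAP should isomerise the but-3-ynoate to the conjugated allenoate in the same flask.

Step 4
Reactants: 3 (3R)-1,3-bis[(TBS)oxy]-3,7-dimethyloct-6-ene; 7 2,2,2-trifluoroethyl buta-2,3-dienoate
Product: 8 2,2,2-trifluoroethyl (2E)-[(2S)-2-{(3R)-3,5-bis[(TBS)oxy]-3-methylpentyl}-3,3-dimethylcyclobutylidene]acetate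
Conditions: chiral B-aryl oxazaborolidine (CBS-type, from diphenylprolinol) activated with AlBr3 (20 mol%, antipode chosen for the configuration shown), 7 (1.5 equiv), CH2Cl2, −78 → −20 °C
Reagents that add atoms: none
Why: Lewis acid-catalysed enantioselective allenoate–alkene [2+2] cycloaddition, in which the CH alkene carbon bonds to the central allenoate carbon and the Me2C carbon to the allenoate CH2 terminus, so the gem-dimethyl carbon ends up next to the chain-bearing carbon (the caryophyllane pattern, which an acrylate would not give); the catalyst sets C1 and the remote C4 centre has no influence.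

Step 5
Reactants: 8 trifluoroethyl cyclobutylideneacetate
Product: 9 (2E)-[(2S)-2-{(3R)-3,5-bis[(TBS)oxy]-3-methylpentyl}-3,3-dimethylcyclobutylidene]acetic acid
Conditions: LiOH, THF/H2O, 0 °C → rt; then 1 M HCl to pH 4
Reagents that add atoms: lithium hydroxide, [Li+].[OH-]
Why: Saponification of the activated trifluoroethyl ester should proceed under conditions that leave both silyl ethers and the allylic C1 centre untouched.

Step 6
Reactants: 9 cyclobutylideneacetic acid
Product: 12 (1S,2R)-2-{(3R)-3-[(TBS)oxy]-5-hydroxy-3-methylpentyl}-3,3-dimethylcyclobutane-1-carbaldehyde, via acyl azide 10 (not isolated), via vinyl isocyanate 11 (not isolated)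
Conditions: DPPA, Et3N, PhMe, 0 °C → rt, then 85 °C; then 1 M HCl, THF, rt; then DBU (0.2 equiv), CH2Cl2, rt
Reagents that add atoms: water, O
Why: Curtius rearrangement of the α,β-unsaturated acid and acid hydrolysis of the vinyl isocyanate (via enamine and iminium) should give the one-carbon-shorter aldehyde with hydrogen at C9, the same acid removing the primary TBS group while the tertiary one survives; DBU equilibration through the enol sets C9 as the thermodynamically favoured trans isomer relative to C1.

Step 7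
Reactants: 12 trans hydroxy aldehyde
Product: 13 (3R)-3-[(TBS)oxy]-5-[(1R,4S)-4-ethynyl-2,2-dimethylcyclobutyl]-3-methylpentan-1-ol
Conditions: dimethyl (1-diazo-2-oxopropyl)phosphonate, K2CO3, MeOH, 0 °C → rt
Reagents that add atoms: dimethyl (1-diazo-2-oxopropyl)phosphonate, CC(=O)C(=[N+]=[N-])P(=O)(OC)OC
Why: Ohira–Bestmann (Seyferth–Gilbert) homologation supplies C13, and its basic medium keeps C9 at the trans equilibrium before the centre becomes non-epimerisable in the alkyne.

Step 8
Reactants: 13 trans ethynylcyclobutane alcohol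
Product: 15 (3R)-3-[(TBS)oxy]-5-[(1R,4S)-4-(1-iodoethenyl)-2,2-dimethylcyclobutyl]-3-methylpentan-1-ol, via bis-aluminium alkenylalane 14 (not isolated)
Conditions: Ni(dppp)Cl2 (3 mol%), DIBAL-H (2.3 equiv), THF, 0 °C → rt; then I2, THF, −78 → 0 °C; aq. Rochelle salt
Reagents that add atoms: iodine, II
Why: Nickel-catalysed α-selective hydroalumination of the terminal alkyne (dppp places aluminium on the internal carbon) followed by iodinolysis of the C–Al bond should give the 1-iodovinyl group, one equivalent of hydride being consumed by the free OH.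

Step 9
Reactants: 15 iodovinyl alcohol
Product: 16 (3R)-3-[(TBS)oxy]-5-[(1R,4S)-4-(1-iodoethenyl)-2,2-dimethylcyclobutyl]-3-methylpentanal
Conditions: Dess–Martin periodinane, NaHCO3, CH2Cl2, 0 °C → rt
Reagents that add atoms: none
Why: Buffered Dess–Martin oxidation is non-basic and should spare the β-silyloxy group and the vinyl iodide.

Step 10
Reactants: 17 syncarpic acid; 18 isovaleraldehyde
Product: 20 2,2,4,4-tetramethyl-6-(3-methylbutylidene)cyclohexane-1,3,5-trione, via piperidine Mannich base 19 (not isolated)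
Conditions: 18 (3 equiv), piperidine (1.0 equiv), CH2Cl2, rt; then 1 M HCl
Reagents that add atoms: none
Why: Knoevenagel condensation through the piperidine Mannich base, which should eliminate to the alkylidene trione on acidification; excess aldehyde suppresses addition of a second syncarpic acid.

Step 11
Reactants: 16 β-silyloxy aldehyde; 20 alkylidene trione
Product: 21 (2S,3R)-3-[(TBS)oxy]-2-[(1R)-1-(2-hydroxy-3,3,5,5-tetramethyl-4,6-dioxocyclohex-1-en-1-yl)-3-methylbutyl]-5-[(1R,4S)-4-(1-iodoethenyl)-2,2-dimethylcyclobutyl]-3-methylpentanal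
Conditions: (S)-α,α-diphenylprolinol trimethylsilyl ether (20 mol%), 20 (1.3 equiv), PhMe, 0 °C → rt
Reagents that add atoms: none
Why: Diarylprolinol silyl ether enamine-catalysed Michael addition, in which the E-enamine of 16, shielded on one face by the catalyst, should add to the doubly activated alkene through the acyclic synclinal transition state, setting C5 by catalyst control and C1' by the syn topicity (the sense known for aldehyde/nitroalkene additions with this catalyst antipode), with C4 as a bystander.

Step 12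
Reactants: 21 Michael adduct
Product: 22 5-hydroxy-4-[(4R,5S,6R)-6-[(TBS)oxy]-5-ethenyl-8-[(1R,4S)-4-(1-iodoethenyl)-2,2-dimethylcyclobutyl]-2,6-dimethyloctan-4-yl]-2,2,6,6-tetramethylcyclohex-4-ene-1,3-dione
Conditions: Ph3PCH3Br, KHMDS, THF, 0 °C; then 21, −78 → 0 °C (3 equiv ylide)
Reagents that add atoms: methyltriphenylphosphonium bromide, C[P+](c1ccccc1)(c1ccccc1)c1ccccc1.[Br-]
Why: Wittig methylenation of the aldehyde (reached through the ring-opened hemiacetal) installs C7; the first equivalent of ylide is consumed by the acidic enol, whose enolate shields ring A, and the low temperature should avoid epimerisation at C5.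

Step 13
Reactants: 22 vinyl silyl ether
Product: 24 (2R,3S,4R)-3-ethenyl-2-{2-[(1R,4S)-4-(1-iodoethenyl)-2,2-dimethylcyclobutyl]ethyl}-2,6,6,8,8-pentamethyl-4-(2-methylpropyl)-3,4-dihydro-2H-chromene-5,7(6H,8H)-dione, via tertiary alcohol 23 (not isolated)
Conditions: aq. HF, MeCN, 0 °C → rt; then PPTS (20 mol%), 4 Å MS, PhMe, 80 °C
Reagents that add atoms: none
Why: Desilylation followed by acid-catalysed vinylogous esterification (addition–elimination of the tertiary OH on the enolised trione with removal of water) should close the dihydropyran without breaking the C4–O bond, so C4 keeps the linalool configuration and C5 and C1' are not touched.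

Step 14
Reactants: 24 seco vinyl iodide
Product: 26 tomentodione B, via B-alkyl-9-BBN borane 25 (not isolated)
Conditions: 9-BBN (1.5 equiv), THF, 0 °C → rt; then slow addition (syringe pump) to Pd(dppf)Cl2 (20 mol%), AsPh3 (40 mol%), Cs2CO3 (3 equiv), DMF/THF/H2O, 50 °C, final concentration about 1 mM
Reagents that add atoms: none
Why: Proposed new method: 9-BBN should hydroborate the monosubstituted C6=C7 vinyl group at C7, after which Pd(0) inserts into the C8–I bond, base-assisted transmetalation transfers the C7 alkyl group intramolecularly and reductive elimination forms C7–C8. The closest known reactions are the intramolecular B-alkyl Suzuki–Miyaura cyclisation of 2-halo-1,ω-dienes to five- and six-membered methylenecycloalkanes and B-alkyl Suzuki–Miyaura macrocyclisations of vinyl iodides; a nine-membered carbocycle has not been closed this way. The ring closes by C(sp3)–C(sp2) coupling at C8 through a ten-membered palladacycle, with the C13 methylene staying exocyclic, and two of the nine ring bonds (C1–C9 in the trans-cyclobutane and C4–C5 in the dihydropyran) are already fixed, which lowers the entropic cost. No stereocentre is formed. The step needs chemoselective hydroboration, which rests on the vinyl group being monosubstituted while the 1-iodoalkene is hindered and electron-poor and the ring A ketones are flanked by quaternary carbons. It also needs cyclisation over oligomerisation (slow addition, high dilution) and coupling over β-hydride elimination or protodeboronation (wide bite angle of dppf, AsPh3), and ring A has no enolisable hydrogen to suffer under the base.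

**Compound list**

1 | (R)-(−)-linalool, (3R)-3,7-dimethylocta-1,6-dien-3-ol | C=C[C@](C)(O)CCC=C(C)C | starting material
2 | (3R)-3,7-dimethyloct-6-ene-1,3-diol | OCC[C@](C)(O)CCC=C(C)C | intermediate
3 | (3R)-1,3-bis[(TBS)oxy]-3,7-dimethyloct-6-ene | CC(C)(C)[Si](C)(C)OCC[C@](C)(O[Si](C)(C)C(C)(C)C)CCC=C(C)C | intermediate
4 | but-3-ynoic acid | C#CCC(=O)O | starting material
5 | 2,2,2-trifluoroethanol | OCC(F)(F)F | starting material
6 | 2,2,2-trifluoroethyl but-3-ynoate (not isolated) | C#CCC(=O)OCC(F)(F)F | intermediate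
7 | 2,2,2-trifluoroethyl buta-2,3-dienoate | C=C=CC(=O)OCC(F)(F)F | intermediate
8 | 2,2,2-trifluoroethyl (2E)-[(2S)-2-{(3R)-3,5-bis[(TBS)oxy]-3-methylpentyl}-3,3-dimethylcyclobutylidene]acetate | CC(C)(C)[Si](C)(C)OCC[C@](C)(O[Si](C)(C)C(C)(C)C)CC[C@@H]1/C(=C/C(=O)OCC(F)(F)F)CC1(C)C | intermediate
9 | (2E)-[(2S)-2-{(3R)-3,5-bis[(TBS)oxy]-3-methylpentyl}-3,3-dimethylcyclobutylidene]acetic acid | CC(C)(C)[Si](C)(C)OCC[C@](C)(O[Si](C)(C)C(C)(C)C)CC[C@@H]1/C(=C/C(=O)O)CC1(C)C | intermediate
10 | acyl azide of 9 (not isolated) | CC(C)(C)[Si](C)(C)OCC[C@](C)(O[Si](C)(C)C(C)(C)C)CC[C@@H]1/C(=C/C(=O)N=[N+]=[N-])CC1(C)C | intermediate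
11 | (E)-[(2S)-cyclobutylidene]methyl isocyanate from 10 (not isolated) | CC(C)(C)[Si](C)(C)OCC[C@](C)(O[Si](C)(C)C(C)(C)C)CC[C@@H]1/C(=C/N=C=O)CC1(C)C | intermediate
12 | (1S,2R)-2-{(3R)-3-[(TBS)oxy]-5-hydroxy-3-methylpentyl}-3,3-dimethylcyclobutane-1-carbaldehyde (trans) | OCC[C@](C)(O[Si](C)(C)C(C)(C)C)CC[C@@H]1[C@@H](C=O)CC1(C)C | intermediate
13 | (3R)-3-[(TBS)oxy]-5-[(1R,4S)-4-ethynyl-2,2-dimethylcyclobutyl]-3-methylpentan-1-ol | OCC[C@](C)(O[Si](C)(C)C(C)(C)C)CC[C@@H]1[C@@H](C#C)CC1(C)C | intermediate
14 | α-alkenylalane with O-aluminium alkoxide (not isolated) | CC(C)C[Al](CC(C)C)OCC[C@](C)(O[Si](C)(C)C(C)(C)C)CC[C@@H]1[C@@H](C(=C)[Al](CC(C)C)CC(C)C)CC1(C)C | intermediate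
15 | (3R)-3-[(TBS)oxy]-5-[(1R,4S)-4-(1-iodoethenyl)-2,2-dimethylcyclobutyl]-3-methylpentan-1-ol | OCC[C@](C)(O[Si](C)(C)C(C)(C)C)CC[C@@H]1[C@@H](C(I)=C)CC1(C)C | intermediate
16 | (3R)-3-[(TBS)oxy]-5-[(1R,4S)-4-(1-iodoethenyl)-2,2-dimethylcyclobutyl]-3-methylpentanal | O=CC[C@](C)(O[Si](C)(C)C(C)(C)C)CC[C@@H]1[C@@H](C(I)=C)CC1(C)C | intermediate
17 | syncarpic acid, 2,2,4,4-tetramethylcyclohexane-1,3,5-trione | CC1(C)C(=O)CC(=O)C(C)(C)C1=O | starting material
18 | isovaleraldehyde, 3-methylbutanal | CC(C)CC=O | starting material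
19 | 5-hydroxy-2,2,6,6-tetramethyl-4-[3-methyl-1-(piperidin-1-yl)butyl]cyclohex-4-ene-1,3-dione (Mannich base, racemic, not isolated) | CC(C)CC(N1CCCCC1)C1=C(O)C(C)(C)C(=O)C(C)(C)C1=O | intermediate
20 | 2,2,4,4-tetramethyl-6-(3-methylbutylidene)cyclohexane-1,3,5-trione | CC(C)CC=C1C(=O)C(C)(C)C(=O)C(C)(C)C1=O | intermediate
21 | (2S,3R)-3-[(TBS)oxy]-2-[(1R)-1-(2-hydroxy-3,3,5,5-tetramethyl-4,6-dioxocyclohex-1-en-1-yl)-3-methylbutyl]-5-[(1R,4S)-4-(1-iodoethenyl)-2,2-dimethylcyclobutyl]-3-methylpentanal (open form of the hemiacetal) | O=C[C@@H]([C@@H](CC(C)C)C1=C(O)C(C)(C)C(=O)C(C)(C)C1=O)[C@](C)(O[Si](C)(C)C(C)(C)C)CC[C@@H]1[C@@H](C(I)=C)CC1(C)C | intermediate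
22 | 5-hydroxy-4-[(4R,5S,6R)-6-[(TBS)oxy]-5-ethenyl-8-[(1R,4S)-4-(1-iodoethenyl)-2,2-dimethylcyclobutyl]-2,6-dimethyloctan-4-yl]-2,2,6,6-tetramethylcyclohex-4-ene-1,3-dione | C=C[C@@H]([C@@H](CC(C)C)C1=C(O)C(C)(C)C(=O)C(C)(C)C1=O)[C@](C)(O[Si](C)(C)C(C)(C)C)CC[C@@H]1[C@@H](C(I)=C)CC1(C)C | intermediate
23 | desilylated tertiary alcohol of 22 (not isolated) | C=C[C@@H]([C@@H](CC(C)C)C1=C(O)C(C)(C)C(=O)C(C)(C)C1=O)[C@](C)(O)CC[C@@H]1[C@@H](C(I)=C)CC1(C)C | intermediate
24 | (2R,3S,4R)-3-ethenyl-2-{2-[(1R,4S)-4-(1-iodoethenyl)-2,2-dimethylcyclobutyl]ethyl}-2,6,6,8,8-pentamethyl-4-(2-methylpropyl)-3,4-dihydro-2H-chromene-5,7(6H,8H)-dione (key-step precursor) | C=C[C@H]1[C@@H](CC(C)C)C2=C(O[C@]1(C)CC[C@@H]1[C@@H](C(I)=C)CC1(C)C)C(C)(C)C(=O)C(C)(C)C2=O | intermediate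
25 | C7 B-alkyl-9-BBN borane of 24 (not isolated) | C1CCC2CCCC1B2CC[C@H]1[C@@H](CC(C)C)C2=C(O[C@]1(C)CC[C@@H]1[C@@H](C(I)=C)CC1(C)C)C(C)(C)C(=O)C(C)(C)C2=O | intermediate
26 | tomentodione B | C=C1CC[C@H]2[C@@H](CC(C)C)C3=C(O[C@]2(C)CC[C@@H]2[C@@H]1CC2(C)C)C(C)(C)C(=O)C(C)(C)C3=O | target

**Step count**

Total: 14 steps. Longest linear sequence: 12 steps (1, 2, 4, 5, 6, 7, 8, 9, 11, 12, 13, 14).

**Steps most likely to fail**

1. Step 14 (proposed new method). Intermolecular coupling may outrun the strained nine-membered closure, the C7 alkyl–palladium or borane may be lost by β-hydride elimination or protodeboronation, or 9-BBN may slowly reduce a ring A carbonyl. The fallback sets out from 24 and returns at 26, forming the same C7–C8 bond by known chromium chemistry. Hydroboration of the vinyl group with 9-BBN and oxidation with sodium perborate would give the primary alcohol F1. Dess–Martin oxidation would give the aldehyde F2. An intramolecular Nozaki–Hiyama–Kishi reaction (CrCl2, cat. NiCl2, DMSO/THF, high dilution), a closure established for nine-membered carbocycles, would give the C7 allylic alcohol F3; its configuration is immaterial. Methyl chloroformate and pyridine would give the methyl carbonate F4. A Tsuji palladium–formate reduction (Pd(OAc)2, PBu3, HCO2NH4) delivers hydride to the more substituted allyl terminus C7 and keeps the methylene exocyclic, giving 26.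

2. Step 11. The enamine may expel silanolate to give a conjugated iminium (β-elimination), the amine catalyst may be held as a Mannich-type adduct or as the salt of the acidic product, and facial control may be weak next to the quaternary C4. The fallback sets out from 16 and returns at 21, replacing catalytic turnover by a stoichiometric, acid-free auxiliary enamine. Condensation of 16 with (S)-2-(methoxymethyl)pyrrolidine over 4 Å molecular sieves would give the E-enamine F5. Addition of 20 at −78 °C (inverse-demand hetero-Diels–Alder/Michael addition of a preformed chiral enamine to a Knoevenagel acceptor) would give the cyclic N,O-aminal F6. Mild hydrolysis with buffered aqueous acetic acid would release 21 and the auxiliary.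

3. Step 13. Acid may ionise the tertiary C4–O bond (loss of configuration, elimination), the hindered tertiary OH may fail to add to the enolised trione, or the enol OH may add to the vinyl group. The fallback sets out from 22 and returns at 24, closing the ring under basic conditions. Oxalyl chloride with catalytic DMF would convert the enol into the vinylogous acid chloride F7. TBAF in THF would then unmask the tertiary alkoxide, which closes the dihydropyran by intramolecular addition–elimination without the C4–O bond ever being at risk.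

**Further compounds**

F1 | step 14 | (2R,3S,4R)-3-(2-hydroxyethyl) analogue of 24 (primary alcohol at C7) | OCC[C@H]1[C@@H](CC(C)C)C2=C(O[C@]1(C)CC[C@@H]1[C@@H](C(I)=C)CC1(C)C)C(C)(C)C(=O)C(C)(C)C2=O
F2 | step 14 | C7 aldehyde of F1 | O=CC[C@H]1[C@@H](CC(C)C)C2=C(O[C@]1(C)CC[C@@H]1[C@@H](C(I)=C)CC1(C)C)C(C)(C)C(=O)C(C)(C)C2=O
F3 | step 14 | 7-hydroxytomentodione B (either C7 epimer) | C=C1C(O)C[C@H]2[C@@H](CC(C)C)C3=C(O[C@]2(C)CC[C@@H]2[C@@H]1CC2(C)C)C(C)(C)C(=O)C(C)(C)C3=O
F4 | step 14 | methyl carbonate of F3 | C=C1C(OC(=O)OC)C[C@H]2[C@@H](CC(C)C)C3=C(O[C@]2(C)CC[C@@H]2[C@@H]1CC2(C)C)C(C)(C)C(=O)C(C)(C)C3=O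
F5 | step 11 | E-enamine of 16 with (S)-2-(methoxymethyl)pyrrolidine | COC[C@@H]1CCCN1/C=C/[C@](C)(O[Si](C)(C)C(C)(C)C)CC[C@@H]1[C@@H](C(I)=C)CC1(C)C
F6 | step 11 | cyclic N,O-aminal (2-amino-3,4-dihydro-2H-pyran) from F5 and 20 | COC[C@@H]1CCCN1C2OC3=C(C(=O)C(C)(C)C(=O)C3(C)C)[C@H](CC(C)C)[C@H]2[C@](C)(O[Si](C)(C)C(C)(C)C)CC[C@@H]1[C@@H](C(I)=C)CC1(C)C
F7 | step 13 | vinylogous acid chloride (β-chloroenone) of 22 | C=C[C@@H]([C@@H](CC(C)C)C1=C(Cl)C(C)(C)C(=O)C(C)(C)C1=O)[C@](C)(O[Si](C)(C)C(C)(C)C)CC[C@@H]1[C@@H](C(I)=C)CC1(C)C
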